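**Strategy.** Everything rests on cutting ring A at C1–C2 and C4–C5: the C3 carbinol next to the gem-dimethyl carbon C4 is an opened 2,2-dimethyloxirane, and the C6 oxygen of ring B makes C5 an enol carbon. In one flask the alkyllithium of an iodomethyl arm on quaternary C10 displaces the triflate of (R)-3,3-dimethylglycidol (C1–C2), then a silyl triflate opens the tethered epoxide at its tertiary carbon with the C5=C6 enol silane (C4–C5), delivering the decalin with O3 silylated and the C6 ketone in place. The precursor is a monocyclic γ-iodo enol silane made by opening a cyclopropyl ketone with trimethylsilyl iodide.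

Key step: step 7

Remark on numbering: atoms carry the usual diterpene numbers (ring A = C1–C5 and C10; ring B = C5–C10; side chain C11–C16 on C9; C17 = methyl on C8). "Syn" and "anti" refer to the C10 methyl group.

Assumption: the target SMILES is read as (3R,5S,6R,8S,9R,10R), i.e. H5, the C9 side chain, O6 and O8 are anti to the C10 methyl, while O3 and the C8 methyl are syn.

Step 1
Reactants: 1 3-methylglutaric acid
Product: 2 4-methylheptane-2,6-dione
Conditions: MeLi (4.5 equiv), THF, 0 °C to rt; inverse quench into 1 M HCl
Reagents that add atoms: methyllithium [Li]C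
Why: Addition of methyllithium to the lithium carboxylates stops at the gem-dialkoxide, which should collapse to the methyl ketone only on acidic work-up (carboxylic acid to methyl ketone conversion with an organolithium).

Step 2
Reactants: 2 4-methylheptane-2,6-dione
Product: 3 (5S)-3,5-dimethylcyclohex-2-en-1-one
Conditions: 9-amino-9-deoxy-epi-cinchona primary amine (pseudo-enantiomer that gives the S enone, 10 mol %), AcOH (30 mol %), toluene, −15 °C
Reagents that add atoms: none
Why: Enamine-catalysed desymmetrising intramolecular aldol condensation, in which the chiral primary amine should select one of the two enantiotopic acetonyl arms and so set the C8 methyl stereocentre, which serves later only as a control element.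

Step 3
Reactants: 3 (5S)-3,5-dimethylcyclohex-2-en-1-one
Product: 4 (1S,4S,6R)-4,6-dimethylbicyclo[4.1.0]heptan-2-one
Conditions: Me3S(O)I, NaH, DMSO, rt to 50 °C
Reagents that add atoms: trimethylsulfoxonium iodide C[S+](C)(C)=O.[I-]
Why: Corey–Chaykovsky cyclopropanation, in which the sulfoxonium ylide should add to the β-carbon (C10) anti to the C8 methyl and close by 3-exo-tet displacement, fixing quaternary C10 relative to C8.

Step 4
Reactants: 4 (1S,4S,6R)-4,6-dimethylbicyclo[4.1.0]heptan-2-one
Product: 5 {[(3S,5S)-3-(iodomethyl)-3,5-dimethylcyclohex-1-en-1-yl]oxy}trimethylsilane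
Conditions: Me3SiI (1.1 equiv), CH2Cl2, −78 to 0 °C; Et3N, pentane, filtration; used crude
Reagents that add atoms: iodotrimethylsilane C[Si](C)(C)I
Why: Ring opening of a cyclopropyl ketone by iodotrimethylsilane, in which O-silylation should turn the ketone into a homo-Michael acceptor and iodide should attack the unhindered CH2 (C1) in SN2 fashion, cleaving the C1–C5 bond that overlaps with the carbonyl π system and leaving the enol silane regiospecifically at C5=C6.

Step 5
Reactants: 6 3-methylbut-2-en-1-ol
Product: 7 [(2R)-3,3-dimethyloxiran-2-yl]methanol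
Conditions: Ti(OiPr)4 (5 mol %), D-(−)-diethyl tartrate (6 mol %), t-BuOOH, 4 Å molecular sieves, CH2Cl2, −20 °C
Reagents that add atoms: tert-butyl hydroperoxide CC(C)(C)OO
Why: Sharpless asymmetric epoxidation of the allylic alcohol, where the D-tartrate ligand should deliver oxygen to the face that gives the R oxirane carbon (the future C3).

Step 6
Reactants: 7 [(2R)-3,3-dimethyloxiran-2-yl]methanol
Product: 8 [(2R)-3,3-dimethyloxiran-2-yl]methyl trifluoromethanesulfonate
Conditions: Tf2O, 2,6-lutidine, CH2Cl2, −78 °C; used cold without purification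
Reagents that add atoms: trifluoromethanesulfonic anhydride O=S(=O)(OS(=O)(=O)C(F)(F)F)C(F)(F)F
Why: O-Sulfonylation of the primary alcohol, which touches no stereocentre and makes C2 a primary electrophile far more reactive than the trisubstituted oxirane.

Step 7
Reactants: 5 {[(3S,5S)-3-(iodomethyl)-3,5-dimethylcyclohex-1-en-1-yl]oxy}trimethylsilane; 8 [(2R)-3,3-dimethyloxiran-2-yl]methyl trifluoromethanesulfonate
Product: 11 cis-fused silyloxy decalone, via alkyllithium 9 (not isolated), via epoxy enol silane 10 (not isolated)
Conditions: t-BuLi (2.1 equiv), Et2O/pentane, −78 °C; CuBr·SMe2 (10 mol %), then 8, −78 to −40 °C; then CH2Cl2, 2,6-di-tert-butyl-4-methylpyridine, TBSOTf (1.2 equiv), −78 °C; aq. NaHCO3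
Reagents that add atoms: tert-butyldimethylsilyl trifluoromethanesulfonate CC(C)(C)[Si](C)(C)OS(=O)(=O)C(F)(F)F
Why: Iodine–lithium exchange gives the neopentyl-type alkyllithium 9, which should displace the primary triflate of 8 (copper-catalysed sp3–sp3 coupling) faster than it opens the hindered trisubstituted oxirane, forming C1–C2 and epoxide 10. The silyl triflate then silylates the oxirane oxygen and the C5=C6 enol silane attacks the tertiary carbon C4 (epoxide-opening cation–olefin cyclisation terminated by an enol silane), forming C4–C5, and loss of the trimethylsilyl group from the oxocarbenium ion leaves the C6 ketone. Ring A closes 6-endo with respect to the oxirane (attack at the more substituted carbon, favoured by the gem-dimethyl group and the strong Lewis acid over 5-exo attack at C3) and exo with respect to the enol double bond. C3 keeps the configuration set in step 5 because its C–O bond is never broken, C10 is already fixed, and the new centre C5 is formed cis to the arm because the tether can reach only the enol face that carries it (this centre is corrected in step 8). Because that face is imposed, the C3 silyloxy group has to lie axial in the closing ring, so the closure goes through a loose, cation-like transition state instead of an anti-periplanar chair; this may cost rate but cannot redirect the bond, since C5 is the only nucleophilic carbon within reach. The step needs chemoselectivity for triflate over oxirane in the first bond and for carbon attack at C4 in the second, and both rest on the contrast between the primary triflate and the tertiary oxirane carbon within 8.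

Step 8
Reactants: 11 cis-fused silyloxy decalone
Product: 14 trans-fused silyloxy enone, via trimethylsilyl enol ether 12 (not isolated), via cis-fused enone 13 (not isolated)
Conditions: LDA, Me3SiCl, THF, −78 °C; Pd(OAc)2 (10 mol %), O2 (1 atm), DMSO, rt; then NaOMe (cat.), MeOH, rt
Reagents that add atoms: none
Why: Saegusa–Ito dehydrogenation, in which kinetic enolisation at the only α-methylene (C7) and β-hydride loss from C8 should give the 7-en-6-one and erase the C8 control centre, after which methoxide should epimerise C5 through the cross-conjugated enolate to the more stable trans ring fusion.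

Step 9
Reactants: 14 trans-fused silyloxy enone
Product: 15 trans-fused β,γ-enone
Conditions: KOtBu (5 equiv), t-BuOH/THF, rt; inverse quench into 10 % aq. AcOH, 0 °C
Reagents that add atoms: none
Why: Deconjugation of an enone by kinetic α-protonation (at C7) of the linear dienolate formed by γ-deprotonation at C9, which should move the double bond to C8=C9 while C5, not part of this dienolate, keeps the trans fusion.

Step 10
Reactants: 15 trans-fused β,γ-enone
Product: 16 homoallylic alcohol
Conditions: Li, NH3 (l)/THF, t-BuOH, −78 °C; NH4Cl
Reagents that add atoms: none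
Why: Dissolving-metal reduction of the hindered ketone, which should give the thermodynamically preferred equatorial alcohol (O6 anti to the C10 methyl), whereas hydride reagents would attack the open face and give the axial epimer; the isolated trisubstituted alkene is inert.

Step 11
Reactants: 16 homoallylic alcohol
Product: 17 ene aldehyde
Conditions: acrolein (3 equiv), Me2AlCl (2.5 equiv), CH2Cl2, −78 to −20 °C
Reagents that add atoms: acrolein C=CC=O
Why: Lewis-acid-promoted ene reaction with acrolein as enophile, in which the new C–C bond should form at the less substituted alkene carbon C9 on the face anti to the axial C10 methyl (setting C9) while a hydrogen of the C8 methyl is transferred, leaving the exocyclic C8=C17 alkene.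

Step 12
Reactants: 17 ene aldehyde
Product: 18 terminal alkyne
Conditions: dimethyl (1-diazo-2-oxopropyl)phosphonate, K2CO3, MeOH, 0 °C to rt
Reagents that add atoms: dimethyl (1-diazo-2-oxopropyl)phosphonate COP(=O)(OC)C(=[N+]=[N-])C(C)=O
Why: Ohira–Bestmann homologation of the aldehyde to the terminal alkyne under mild carbonate conditions that should leave every stereocentre, the silyl ether and the free alcohol untouched.

Step 13
Reactants: 18 terminal alkyne
Product: 19 spiro-epoxide
Conditions: VO(acac)2 (5 mol %), t-BuOOH, CH2Cl2, 0 °C to rt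
Reagents that add atoms: tert-butyl hydroperoxide CC(C)(C)OO
Why: Hydroxyl-directed epoxidation, in which the vanadium alkoxide of the equatorial homoallylic C6 hydroxyl should deliver oxygen to the face of C8=C17 on its own side, placing O8 anti to the C10 methyl, while the alkyne does not react.

Step 14
Reactants: 19 spiro-epoxide
Product: 20 alkyne diol
Conditions: LiAlH4, THF, 0 °C to rt
Reagents that add atoms: none
Why: Hydride opening of the spiro-epoxide by SN2 attack at its unsubstituted CH2, which should create the C8 methyl and leave the tertiary C8–O bond with its configuration intact.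

Step 15
Reactants: 20 alkyne diol
Product: 21 diene diol
Conditions: ethylene (1 atm), second-generation Grubbs catalyst RuCl2(=CHPh)(PCy3)(H2IMes) (5 mol %), toluene, 50 °C
Reagents that add atoms: ethylene C=C
Why: Enyne cross-metathesis of the terminal alkyne with ethylene, which should convert C13≡C14 directly into the 2-substituted buta-1,3-diene in the presence of free hydroxyl groups.

Step 16
Reactants: 21 diene diol
Product: 22 silyl-protected acetate
Conditions: Ac2O, pyridine, DMAP (cat.), CH2Cl2, rt
Reagents that add atoms: acetic anhydride CC(=O)OC(C)=O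
Why: Acylation of the only free secondary alcohol (C6), since the tertiary C8 hydroxyl should not react under these conditions and O3 is silylated.

Step 17
Reactants: 22 silyl-protected acetate
Product: 23 CNP0351600.2
Conditions: HF·pyridine, pyridine/THF, 0 °C to rt
Reagents that add atoms: none
Why: Fluoride-mediated cleavage of the hindered silyl ether under buffered conditions that should spare the acetate, the tertiary alcohol and the diene.

**Compound list**

1 | 3-methylglutaric acid | OC(=O)CC(C)CC(O)=O | starting material
2 | 4-methylheptane-2,6-dione | CC(=O)CC(C)CC(C)=O | intermediate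
3 | (5S)-3,5-dimethylcyclohex-2-en-1-one | C[C@H]1CC(C)=CC(=O)C1 | intermediate
4 | (1S,4S,6R)-4,6-dimethylbicyclo[4.1.0]heptan-2-one (cyclopropane CH2 anti to the C4 methyl) | C1[C@]2(C)C[C@@H]2C(=O)C[C@H]1C | intermediate
5 | {[(3S,5S)-3-(iodomethyl)-3,5-dimethylcyclohex-1-en-1-yl]oxy}trimethylsilane | C1[C@](C)(CI)C=C(O[Si](C)(C)C)C[C@H]1C | intermediate
6 | 3-methylbut-2-en-1-ol (prenol) | CC(C)=CCO | starting material
7 | [(2R)-3,3-dimethyloxiran-2-yl]methanol | OC[C@H]1OC1(C)C | intermediate
8 | [(2R)-3,3-dimethyloxiran-2-yl]methyl trifluoromethanesulfonate | O=S(=O)(OC[C@H]1OC1(C)C)C(F)(F)F | intermediate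
9 | alkyllithium: compound 5 with lithium in place of iodine, same configuration | C1[C@](C)(C[Li])C=C(O[Si](C)(C)C)C[C@H]1C | intermediate
10 | epoxy enol silane: compound 5 with the [(2R)-3,3-dimethyloxiran-2-yl]methyl group in place of iodine | C1[C@](C)(CC[C@H]2OC2(C)C)C=C(O[Si](C)(C)C)C[C@H]1C | intermediate
11 | cis-fused silyloxy decalone: 3-(tert-butyldimethylsilyloxy)-4,4,8,10-tetramethyldecalin-6-one; O3, H5 and the 8-methyl syn; C3 and C10 as in the target | C1[C@]2(C)CC[C@@H](O[Si](C)(C)C(C)(C)C)C(C)(C)[C@@H]2C(=O)C[C@H]1C | intermediate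
12 | trimethylsilyl enol ether of 11 (C6=C7) | C1[C@]2(C)CC[C@@H](O[Si](C)(C)C(C)(C)C)C(C)(C)[C@@H]2C(O[Si](C)(C)C)=C[C@H]1C | intermediate
13 | cis-fused enone: 3-(tert-butyldimethylsilyloxy)-4,4,8,10-tetramethyldecal-7-en-6-one; H5 syn | C1[C@]2(C)CC[C@@H](O[Si](C)(C)C(C)(C)C)C(C)(C)[C@@H]2C(=O)C=C1C | intermediate
14 | trans-fused silyloxy enone: C5 epimer of 13; H5 anti, O3 syn | C1[C@]2(C)CC[C@@H](O[Si](C)(C)C(C)(C)C)C(C)(C)[C@H]2C(=O)C=C1C | intermediate
15 | trans-fused β,γ-enone: 3-(tert-butyldimethylsilyloxy)-4,4,8,10-tetramethyldecal-8-en-6-one; C8=C9; H5 anti | C1[C@]2(C)CC[C@@H](O[Si](C)(C)C(C)(C)C)C(C)(C)[C@H]2C(=O)CC=1C | intermediate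
16 | homoallylic alcohol: 6-ol of 15; O6 anti (equatorial) | C1[C@]2(C)CC[C@@H](O[Si](C)(C)C(C)(C)C)C(C)(C)[C@H]2[C@H](O)CC=1C | intermediate
17 | ene aldehyde: 3-oxopropyl chain on C9 (anti), exocyclic C8=C17, 6-OH anti, 3-OTBS syn | O=CCC[C@@H]1[C@]2(C)CC[C@@H](O[Si](C)(C)C(C)(C)C)C(C)(C)[C@H]2[C@H](O)CC1=C | intermediate
18 | terminal alkyne: but-3-ynyl chain on C9 (anti), otherwise as 17 | C#CCC[C@@H]1[C@]2(C)CC[C@@H](O[Si](C)(C)C(C)(C)C)C(C)(C)[C@H]2[C@H](O)CC1=C | intermediate
19 | spiro-epoxide: 8,17-epoxide of 18; epoxide oxygen anti, CH2 syn | C#CCC[C@@H]1[C@]2(C)CC[C@@H](O[Si](C)(C)C(C)(C)C)C(C)(C)[C@H]2[C@H](O)C[C@@]13CO3 | intermediate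
20 | alkyne diol: 6,8-diol; O6 and O8 anti, 8-methyl syn | C#CCC[C@@H]1[C@]2(C)CC[C@@H](O[Si](C)(C)C(C)(C)C)C(C)(C)[C@H]2[C@H](O)C[C@]1(C)O | intermediate
21 | diene diol: 3-O-silyl ether of the 6-deacetyl target | C=CC(=C)CC[C@@H]1[C@]2(C)CC[C@@H](O[Si](C)(C)C(C)(C)C)C(C)(C)[C@H]2[C@H](O)C[C@]1(C)O | intermediate
22 | silyl-protected acetate: 3-O-tert-butyldimethylsilyl ether of the target | C=CC(=C)CC[C@@H]1[C@]2(C)CC[C@@H](O[Si](C)(C)C(C)(C)C)C(C)(C)[C@H]2[C@H](OC(C)=O)C[C@]1(C)O | intermediate
23 | CNP0351600.2: (3R,5S,6R,8S,9R,10R)-3,8-dihydroxylabda-13(16),14-dien-6-yl acetate | C=CC(=C)CC[C@@H]1[C@]2(C)CC[C@@H](O)C(C)(C)[C@H]2[C@H](OC(C)=O)C[C@]1(C)O | target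

**Step count.** Total: 17 steps. Longest linear sequence: 15 steps (steps 1–4, then 7–17); steps 5–6 form a two-step branch.

**Steps most likely to fail**

Step 7 (key step). Two processes may go wrong. The trimethylsilyl group may migrate from oxygen to the carbanionic carbon of 9. More seriously, ring closure may be slow because the C3 silyloxy group must sit axial and the oxirane cannot open through an anti-periplanar chair, so that a 1,2-hydride shift or elimination of the activated oxirane overtakes C–C bond formation. The fallback sets out from 5 and 6 and comes back at 16; it uses the enantiomeric oxirane, which closes through the ordinary chair, and corrects C3 later by oxidation and thermodynamic reduction. Prenol 6 is epoxidised with L-(+)-diethyl tartrate to [(2S)-3,3-dimethyloxiran-2-yl]methanol F1 and converted to the (2S)-triflate F2. The alkyllithium 9 from 5 is coupled with F2 (CuBr·SMe2) to the diastereomeric epoxy enol silane F3, which is isolated and cyclised with MeAlCl2 in CH2Cl2 at −78 °C to the cis-fused 3-epi hydroxy decalone F4. 2-Iodoxybenzoic acid in DMSO dehydrogenates it to the cis-fused 3-epi hydroxy enone F5. KOtBu in t-BuOH followed by a kinetic quench epimerises C5 and deconjugates to the trans-fused 3-epi hydroxy β,γ-enone F6. Swern oxidation gives the 3,6-diketone F7, and Li in NH3 reduces both ketones to the equatorial alcohols of the 3,6-diol F8. TBSCl and imidazole silylate the less hindered C3 hydroxyl to give 16.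

Step 11. Hetero-Diels–Alder addition or polymerisation of acrolein may win over the ene reaction at the hindered C9, and the hydrogen transfer may lose regiocontrol. The fallback sets out from 16 and comes back at 18. The carbonyl-ene reaction with formaldehyde (paraformaldehyde, Me2AlCl, CH2Cl2) forms the C9–C11 bond with the same facial preference and gives the hydroxymethyl diol F9. The primary hydroxyl is triflated selectively (Tf2O, 2,6-lutidine, −78 °C) to the primary triflate F10. Displacement with 3-(trimethylsilyl)prop-2-ynyllithium gives the silyl alkyne F11, and K2CO3 in MeOH removes the alkynyl silyl group to give 18.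

Step 9. Reconjugation during the quench, proton loss from the C8 methyl instead of C9, and partial epimerisation at C5 may occur. The fallback sets out from 14 and comes back at 15. Soft enolisation with Me3SiOTf and Et3N gives the isolable silyl dienol ether F12 (6-silyloxy-6,8-diene), which is protonated at C7 under fluoride (TBAF, AcOH, THF, −78 °C) to give 15.

**Further compounds**

F1 | step 7 | [(2S)-3,3-dimethyloxiran-2-yl]methanol | OC[C@@H]1OC1(C)C
F2 | step 7 | [(2S)-3,3-dimethyloxiran-2-yl]methyl trifluoromethanesulfonate | O=S(=O)(OC[C@@H]1OC1(C)C)C(F)(F)F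
F3 | step 7 | diastereomeric epoxy enol silane (2S oxirane) | C1[C@](C)(CC[C@@H]2OC2(C)C)C=C(O[Si](C)(C)C)C[C@H]1C
F4 | step 7 | cis-fused 3-epi hydroxy decalone (O3 anti, H5 syn) | C1[C@]2(C)CC[C@H](O)C(C)(C)[C@@H]2C(=O)C[C@H]1C
F5 | step 7 | cis-fused 3-epi hydroxy enone | C1[C@]2(C)CC[C@H](O)C(C)(C)[C@@H]2C(=O)C=C1C
F6 | step 7 | trans-fused 3-epi hydroxy β,γ-enone | C1[C@]2(C)CC[C@H](O)C(C)(C)[C@H]2C(=O)CC=1C
F7 | step 7 | trans-fused 4,4,8,10-tetramethyldecal-8-ene-3,6-dione | C1[C@]2(C)CCC(=O)C(C)(C)[C@H]2C(=O)CC=1C
F8 | step 7 | 3,6-diol (O3 syn, O6 anti) | C1[C@]2(C)CC[C@@H](O)C(C)(C)[C@H]2[C@H](O)CC=1C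
F9 | step 11 | hydroxymethyl diol (CH2OH on C9 anti, exocyclic C8=C17) | OC[C@@H]1[C@]2(C)CC[C@@H](O[Si](C)(C)C(C)(C)C)C(C)(C)[C@H]2[C@H](O)CC1=C
F10 | step 11 | primary triflate of F9 | O=S(=O)(OC[C@@H]1[C@]2(C)CC[C@@H](O[Si](C)(C)C(C)(C)C)C(C)(C)[C@H]2[C@H](O)CC1=C)C(F)(F)F
F11 | step 11 | C-trimethylsilyl derivative of alkyne 18 | C[Si](C)(C)C#CCC[C@@H]1[C@]2(C)CC[C@@H](O[Si](C)(C)C(C)(C)C)C(C)(C)[C@H]2[C@H](O)CC1=C
F12 | step 9 | silyl dienol ether of 14 (6-trimethylsilyloxy-6,8-diene) | C1[C@]2(C)CC[C@@H](O[Si](C)(C)C(C)(C)C)C(C)(C)[C@H]2C(O[Si](C)(C)C)=CC=1C
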